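**Plan**

1. Target numbering: ring C1 (CO2H), C2 (OH), C4 (OMe), C6 (side chain C1'–C13', C2' = ketone). The hard part is the carboxyl wedged between C2–O and the C6 arm, whose ketone sits β to the ring.
2. Retrosynthesis: the carboxyl O is re-closed onto C2' (the keto acid is a hydrated isocoumarin; C2–OH is masked as OMe, C13'–OH as pivalate). Three bonds of that isocoumarin are then cut at once: C6–C1', C1–CO2 and carboxyl O–C2', giving 3,5-dimethoxybenzyne, a C13 terminal alkyne and CO2.
3. Enabling feature: CO2H on C1 and the CH2–C(=O) arm on the neighbouring C6 are a carboxylate-hydrated aryl alkyne. The C2 oxygen next to C1 polarises the C1≡C6 aryne so that the acetylide carbon bonds to C6 and copper, then CO2, to C1.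
4. Forward: an o-silylaryl triflate from 3,5-dimethoxyphenol (steps 1–3) and an alkyne pivalate from 11-bromoundecan-1-ol (steps 4–5) are joined with CO2, which closes the pyranone ring (step 6). Chelation-controlled O-demethylation at the oxygen peri to the lactone carbonyl follows (step 7), then hydrolysis opens the lactone to acid plus ketone and frees the alcohol (step 8).
5. Stereochemistry: none to set.

Key step: step 6

Remark: the target has no stereocentre and no stereogenic double bond; it is achiral, so the requirement of a single enantiomer is met by the constitution alone.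

**Step 1**
Reactants: 1 3,5-dimethoxyphenol
Product: 2 3,5-dimethoxyphenyl N-isopropylcarbamate
Conditions: i-PrNCO, Et3N (cat.), CH2Cl2, rt
Reagents that add atoms: isopropyl isocyanate, CC(C)N=C=O
Why: Base-catalysed addition of the phenol to the isocyanate (carbamoylation) should install an N-monoalkyl carbamate that serves as a removable ortho-directing group.

**Step 2**
Reactants: 2 3,5-dimethoxyphenyl N-isopropylcarbamate
Product: 6 3,5-dimethoxy-2-(trimethylsilyl)phenyl N-isopropylcarbamate, via N-silyl carbamate 3 (not isolated), via ortho-lithiated N-silyl carbamate 4 (not isolated), via C-silylated N-silyl carbamate 5 (not isolated)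
Conditions: TBSOTf, TMEDA, Et2O, 0 °C → rt; then n-BuLi (2 equiv), TMEDA, −78 °C; TMSCl, −78 °C → rt; 2 M HCl work-up
Reagents that add atoms: chlorotrimethylsilane, C[Si](C)(C)Cl
Why: Directed ortho-metalation: after in situ N-silylation the O-carbamate should steer n-BuLi/TMEDA to C2, the site between the carbamate and a methoxy group (C2 and C6 are equivalent by symmetry), the aryllithium is silylated by TMSCl, and the N-silyl group is lost on acidic work-up.

**Step 3**
Reactants: 6 3,5-dimethoxy-2-(trimethylsilyl)phenyl N-isopropylcarbamate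
Product: 8 3,5-dimethoxy-2-(trimethylsilyl)phenyl trifluoromethanesulfonate, via DBU-H phenoxide 7 (not isolated)
Conditions: DBU, Et2NH, MeCN, 40 °C; then PhNTf2, rt
Reagents that add atoms: N-phenylbis(trifluoromethanesulfonimide), O=S(=O)(N(c1ccccc1)S(=O)(=O)C(F)(F)F)C(F)(F)F
Why: DBU-induced E1cB loss of isopropyl isocyanate (trapped by Et2NH as a urea) should free the phenoxide, which is triflated in the same flask by PhNTf2, the standard way to an o-silylaryl triflate aryne precursor.

**Step 4**
Reactants: 9 11-bromoundecan-1-ol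
Product: 10 tridec-12-yn-1-ol
Conditions: LiC≡CH·H2NCH2CH2NH2 (2.5 equiv), DMSO, 5 °C → rt; aqueous work-up
Reagents that add atoms: lithium acetylide–ethylenediamine complex, [Li+].[C-]#C.NCCN
Why: SN2 alkylation of acetylide by the primary bromide in DMSO should give the terminal alkyne, the first equivalent of acetylide converting the hydroxyl into its lithium alkoxide.

**Step 5**
Reactants: 10 tridec-12-yn-1-ol
Product: 11 tridec-12-yn-1-yl pivalate
Conditions: PivCl, pyridine, DMAP (cat.), CH2Cl2, 0 °C → rt
Reagents that add atoms: pivaloyl chloride, CC(C)(C)C(=O)Cl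
Why: DMAP-catalysed O-acylation should give a hindered ester that tolerates fluoride, carbonate and BCl3 and is removed in the final hydrolysis without an extra step.

**Step 6**
Reactants: 8 3,5-dimethoxy-2-(trimethylsilyl)phenyl trifluoromethanesulfonate (1.5 equiv, added in portions); 11 tridec-12-yn-1-yl pivalate
Product: 17 11-(6,8-dimethoxy-1-oxo-1H-isochromen-3-yl)undecyl pivalate, via 3,5-dimethoxybenzyne 12 (not isolated), via copper acetylide 13 (not isolated), via aryl copper 14 (not isolated), via copper carboxylate 15 (not isolated), via vinyl copper 16 (not isolated)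
Conditions: IPrCuCl (10 mol %), CsF, Cs2CO3, CO2 (1 atm), dry MeCN, 100 °C (sealed vessel)
Reagents that add atoms: carbon dioxide, O=C=O
Why: Fluoride strips the silyl group of 8 and triflate leaves to give aryne 12, the copper acetylide 13 formed from 11 adds across the strained triple bond (carbocupration) to give aryl copper 14, CO2 inserts into its C–Cu bond to give carboxylate 15, the carboxylate oxygen adds to the copper-activated alkyne to give vinyl copper 16, and protonolysis by a further molecule of 11 releases 17 and returns 13. The closest known reaction type is the NHC–copper-catalysed three-component coupling of arynes, terminal alkynes and CO2 to 3-substituted isocoumarins. The only ring closed is the pyranone, by 6-endo-dig attack of the carboxylate oxygen on the alkyne carbon that bears the alkyl chain, so that one CO2 oxygen becomes the later ketone oxygen at C2'. No stereocentre is formed. The step needs the acetylide to bond to the aryne carbon remote from the flanking methoxy group: the inductively withdrawing C3 methoxy distorts the aryne so that this carbon is the more electrophilic one, and copper (hence the CO2 carbon) ends up next to the oxygen, where induction and coordination stabilise it. 6-endo over 5-exo closure should be secured by π-activation of the alkyne by the carbophilic NHC–Cu(I) and by the alkyl group on the distal alkyne carbon, and the pivalate and both methyl ethers are inert to CsF/Cs2CO3 in dry MeCN.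

**Step 7**
Reactants: 17 11-(6,8-dimethoxy-1-oxo-1H-isochromen-3-yl)undecyl pivalate
Product: 19 11-(8-hydroxy-6-methoxy-1-oxo-1H-isochromen-3-yl)undecyl pivalate, via dichloroboron phenoxide 18 (not isolated)
Conditions: BCl3 (1.5 equiv), CH2Cl2, −78 → 0 °C; then H2O
Reagents that add atoms: none
Why: Chelation-controlled ether cleavage: BCl3 should bind the lactone carbonyl and the peri C8 methoxy oxygen in a six-membered chelate so that chloride removes only that methyl group, leaving the C6 methoxy, the enol lactone and the pivalate untouched at low temperature.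

**Step 8**
Reactants: 19 11-(8-hydroxy-6-methoxy-1-oxo-1H-isochromen-3-yl)undecyl pivalate
Product: 21 2-hydroxy-6-(13-hydroxy-2-oxotridecyl)-4-methoxybenzoic acid, via dipotassium salt 20 (not isolated)
Conditions: KOH (6 equiv), 1,4-dioxane/H2O, 70 °C; then 1 M HCl to pH 3, 0 °C, extraction without heating
Reagents that add atoms: potassium hydroxide, [K+].[OH-]
Why: Hydroxide should add to the lactone carbonyl (acyl substitution) and expel the enolate, which tautomerises to the C2' ketone, while the same conditions saponify the pivalate; cold, mild acidification should release the keto acid without re-closure to the enol lactone.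

**Compound list**

1 | 3,5-dimethoxyphenol | COc1cc(O)cc(OC)c1 | starting material
2 | 3,5-dimethoxyphenyl N-isopropylcarbamate | COc1cc(OC)cc(OC(=O)NC(C)C)c1 | intermediate
3 | 3,5-dimethoxyphenyl N-(tert-butyldimethylsilyl)-N-isopropylcarbamate | COc1cc(OC)cc(OC(=O)N(C(C)C)[Si](C)(C)C(C)(C)C)c1 | intermediate (not isolated)
4 | 2-lithio-3,5-dimethoxyphenyl N-(tert-butyldimethylsilyl)-N-isopropylcarbamate | COc1cc(OC)c([Li])c(OC(=O)N(C(C)C)[Si](C)(C)C(C)(C)C)c1 | intermediate (not isolated)
5 | 3,5-dimethoxy-2-(trimethylsilyl)phenyl N-(tert-butyldimethylsilyl)-N-isopropylcarbamate | COc1cc(OC)c([Si](C)(C)C)c(OC(=O)N(C(C)C)[Si](C)(C)C(C)(C)C)c1 | intermediate (not isolated)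
6 | 3,5-dimethoxy-2-(trimethylsilyl)phenyl N-isopropylcarbamate | COc1cc(OC)c([Si](C)(C)C)c(OC(=O)NC(C)C)c1 | intermediate
7 | DBU-H+ 3,5-dimethoxy-2-(trimethylsilyl)phenoxide | COc1cc(OC)c([Si](C)(C)C)c([O-])c1.C1CCC2=[NH+]CCCN2CC1 | intermediate (not isolated)
8 | 3,5-dimethoxy-2-(trimethylsilyl)phenyl trifluoromethanesulfonate | COc1cc(OC)c([Si](C)(C)C)c(OS(=O)(=O)C(F)(F)F)c1 | intermediate
9 | 11-bromoundecan-1-ol | OCCCCCCCCCCCBr | starting material
10 | tridec-12-yn-1-ol | C#CCCCCCCCCCCCO | intermediate
11 | tridec-12-yn-1-yl pivalate | C#CCCCCCCCCCCCOC(=O)C(C)(C)C | intermediate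
12 | 3,5-dimethoxybenzyne (1,2-didehydro-3,5-dimethoxybenzene) | COC1=CC(OC)=CC#C1 | intermediate (not isolated)
13 | (IPr)copper(I) 13-(pivaloyloxy)tridec-1-yn-1-ide | CC(C)c1cccc(C(C)C)c1N1C=C[N+](c2c(C(C)C)cccc2C(C)C)=C1[Cu-]C#CCCCCCCCCCCCOC(=O)C(C)(C)C | intermediate (not isolated)
14 | (IPr)copper(I) 2,4-dimethoxy-6-[13-(pivaloyloxy)tridec-1-yn-1-yl]phenyl | CC(C)c1cccc(C(C)C)c1N1C=C[N+](c2c(C(C)C)cccc2C(C)C)=C1[Cu-]c1c(OC)cc(OC)cc1C#CCCCCCCCCCCCOC(=O)C(C)(C)C | intermediate (not isolated)
15 | (IPr)copper(I) 2,4-dimethoxy-6-[13-(pivaloyloxy)tridec-1-yn-1-yl]benzoate | CC(C)c1cccc(C(C)C)c1N1C=C[N+](c2c(C(C)C)cccc2C(C)C)=C1[Cu-]OC(=O)c1c(OC)cc(OC)cc1C#CCCCCCCCCCCCOC(=O)C(C)(C)C | intermediate (not isolated)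
16 | (IPr)copper(I) 6,8-dimethoxy-1-oxo-3-[11-(pivaloyloxy)undecyl]-1H-isochromen-4-yl | CC(C)c1cccc(C(C)C)c1N1C=C[N+](c2c(C(C)C)cccc2C(C)C)=C1[Cu-]C1=C(CCCCCCCCCCCOC(=O)C(C)(C)C)OC(=O)c2c(OC)cc(OC)cc12 | intermediate (not isolated)
17 | 11-(6,8-dimethoxy-1-oxo-1H-isochromen-3-yl)undecyl pivalate | COc1cc(OC)c2c(c1)C=C(CCCCCCCCCCCOC(=O)C(C)(C)C)OC2=O | intermediate
18 | 11-[8-(dichloroboranyloxy)-6-methoxy-1-oxo-1H-isochromen-3-yl]undecyl pivalate | COc1cc(OB(Cl)Cl)c2c(c1)C=C(CCCCCCCCCCCOC(=O)C(C)(C)C)OC2=O | intermediate (not isolated)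
19 | 11-(8-hydroxy-6-methoxy-1-oxo-1H-isochromen-3-yl)undecyl pivalate | COc1cc(O)c2c(c1)C=C(CCCCCCCCCCCOC(=O)C(C)(C)C)OC2=O | intermediate
20 | dipotassium 2-(13-hydroxy-2-oxotridecyl)-4-methoxy-6-oxidobenzoate | COc1cc([O-])c(C(=O)[O-])c(CC(=O)CCCCCCCCCCCO)c1.[K+].[K+] | intermediate (not isolated)
21 | 2-hydroxy-6-(13-hydroxy-2-oxotridecyl)-4-methoxybenzoic acid | COc1cc(O)c(C(=O)O)c(CC(=O)CCCCCCCCCCCO)c1 | target

**Step count and risks**

Total step count: 8. Longest linear sequence: 6 steps (steps 1–3 and 6–8, from 3,5-dimethoxyphenol); the alkyne branch has 2 steps (4–5).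

Steps most likely to fail:

1. Step 6 (key step). The aryl–copper intermediate may be protonated before it captures CO2, the copper acetylide may be diverted by reversible carboxylation, or the carboxylate may close 5-exo on the alkyne to an alkylidene phthalide. The fallback sets out from 11 and comes back at 17, making the three bonds one after another. Sonogashira coupling of 11 with commercially available 2-bromo-4,6-dimethoxybenzaldehyde F1 (Pd(PPh3)2Cl2, CuI, Et3N, 70 °C) should give 13-(2-formyl-3,5-dimethoxyphenyl)tridec-12-yn-1-yl pivalate F2. Pinnick oxidation (NaClO2, NaH2PO4, 2-methyl-2-butene, t-BuOH/H2O) should give 2,4-dimethoxy-6-[13-(pivaloyloxy)tridec-1-yn-1-yl]benzoic acid F3. Catalytic TfOH in CH2Cl2 should then close the acid 6-endo-dig on the alkyne to 17.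

2. Step 8. Cleavage of the hindered pivalate may be incomplete at temperatures the product tolerates, and the keto acid may re-close to the enol lactone or lose CO2 during acidification and isolation. The fallback sets out from 10 and comes back at 21; it carries the alcohol as an acetal that falls off in the Lewis-acid step, so that the last step is only a mild lactone opening. 10 with 3,4-dihydro-2H-pyran and PPTS (CH2Cl2, rt) should give 2-(tridec-12-yn-1-yloxy)tetrahydro-2H-pyran F4 (racemic at the acetal carbon, of no consequence). The coupling of step 6 applied to F4, 8 and CO2 should give 6,8-dimethoxy-3-[11-(tetrahydro-2H-pyran-2-yloxy)undecyl]-1H-isochromen-1-one F5. BCl3 (3 equiv, CH2Cl2, −78 → 0 °C, aqueous work-up) should cleave the C8 methyl ether and the acetal to give 8-hydroxy-3-(11-hydroxyundecyl)-6-methoxy-1H-isochromen-1-one F6. LiOH in THF/H2O at rt, followed by acidification to pH 4 at 0 °C, should then give 21.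

3. Step 7. Site selectivity between the two methyl ethers may be lost, or the Lewis acid may open the enol lactone. The fallback sets out from 17 and comes back at 19. Exhaustive demethylation with BBr3 (excess, CH2Cl2, −78 °C → rt) should give 11-(6,8-dihydroxy-1-oxo-1H-isochromen-3-yl)undecyl pivalate F7. MeI (1.05 equiv) and K2CO3 in acetone should then methylate only the C6 hydroxyl, because the C8 hydroxyl is held in a hydrogen bond to the lactone carbonyl, giving 19.

**Further compounds**

F1 | step 6 | 2-bromo-4,6-dimethoxybenzaldehyde | COc1cc(OC)c(C=O)c(Br)c1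
F2 | step 6 | 13-(2-formyl-3,5-dimethoxyphenyl)tridec-12-yn-1-yl pivalate | COc1cc(OC)c(C=O)c(C#CCCCCCCCCCCCOC(=O)C(C)(C)C)c1
F3 | step 6 | 2,4-dimethoxy-6-[13-(pivaloyloxy)tridec-1-yn-1-yl]benzoic acid | COc1cc(OC)c(C(=O)O)c(C#CCCCCCCCCCCCOC(=O)C(C)(C)C)c1
F4 | step 8 | 2-(tridec-12-yn-1-yloxy)tetrahydro-2H-pyran | C#CCCCCCCCCCCCOC1CCCCO1
F5 | step 8 | 6,8-dimethoxy-3-[11-(tetrahydro-2H-pyran-2-yloxy)undecyl]-1H-isochromen-1-one | COc1cc(OC)c2c(c1)C=C(CCCCCCCCCCCOC1CCCCO1)OC2=O
F6 | step 8 | 8-hydroxy-3-(11-hydroxyundecyl)-6-methoxy-1H-isochromen-1-one | COc1cc(O)c2c(c1)C=C(CCCCCCCCCCCO)OC2=O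
F7 | step 7 | 11-(6,8-dihydroxy-1-oxo-1H-isochromen-3-yl)undecyl pivalate | Oc1cc(O)c2c(c1)C=C(CCCCCCCCCCCOC(=O)C(C)(C)C)OC2=O
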